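In a one-step world substrate turns straight into target by a first-order step, and the curve is steepest at the start. Alder's target rose more slowly over the first 0.500 d than between 1.67 d and 3.00 d, so I reckoned with a chain.

| flask | substrate | partner | protic impurity | remark | time |
|---|---|---|---|---|---|
| alder | 0.34 M | 1.36 M | 0.17 M | run made earlier |  |
| maple | 0.34 M | 0.68 M | 0.17 M | run made earlier |  |
| ash | 0.34 M | 2.7 M | 0.17 M | run made earlier |  |
| oak | 0.34 M | 1.36 M | 0.26 M | run made earlier |  |
| Saturday's | 0.34 M | 1.36 M | 0.170 M | a single well-mixed tank run continuously and read at steady state, 100 d in it on average |  |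
| Friday's | 0.34 M | 1.36 M | 0.170 M | a single well-mixed tank run continuously and read at steady state, 10 d in it on average |  |
| Thursday's | 0.34 M | 1.36 M | 0.170 M | everything together in a closed stirred flask, run for 10 d | 10 d |
| Wednesday's | 0.34 M (fed, over 5.00 d) | 1.36 M | 0.170 M | all but substrate at the start; substrate goes in evenly over 5.00 d, the run ends at 10 d | 10 d |

| run | time / d | target / % |
|---|---|---|
| alder | 0.500 | 1.5 |
| alder | 0.833 | 4.1 |
| alder | 1.67 | 14.9 |
| alder | 3.00 | 31.1 |
| alder | 6.00 | 54.6 |
| maple | 0.625 | 0.4 |
| maple | 2.08 | 7.9 |
| maple | 4.00 | 15.8 |
| maple | 6.00 | 23.8 |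
| maple | 8.00 | 28.9 |
| ash | 1.67 | 29.9 |
| ash | 3.00 | 56.4 |
| ash | 5.00 | 78.3 |
| ash | 6.00 | 83.3 |
| ash | 8.00 | 87.5 |
| oak | 0.625 | 3.4 |
| oak | 1.25 | 8.4 |
| oak | 2.50 | 23.3 |
| oak | 4.00 | 39.3 |
| oak | 8.00 | 59.7 |

(readings scatter by 1 percentage point)

- the stated concentrations are those of everything mixed, before any reaction; amounts are the same in each set-up
- steps thought possible: substrate -> intermediate A; partner + intermediate A -> intermediate B; partner + intermediate B -> target; intermediate B -> side product; partner + protic impurity -> quenched reagent
- the feed brings no volume worth counting
- the earlier runs were made in a closed, stirred flask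

- order of the set-ups by the amount of target at the outlet or at the end, in percent of the substrate put in, highest first (Saturday's / Friday's / Thursday's / Wednesday's)
- amount of target at the outlet or at the end, in percent of the substrate put in, Saturday's
- amount of target at the outlet or at the end, in percent of the substrate put in, Friday's
- amount of target at the outlet or at the end, in percent of the substrate put in, Thursday's
- amount of target at the outlet or at the end, in percent of the substrate put in, Wednesday's

The first step, substrate → intermediate A, uses no partner, so I looked for its time where the partner steps ran quickest. That was ash, with twice alder's [partner] and the highest of the runs. Late in ash, the climb fell from 0.0500 d⁻¹ of the charge to 0.0210 d⁻¹ across 1.50 d. Substrate and intermediate A can both still feed this tail, and it falls no faster than the slower of them drains, so I took the 1.73 d it gives as a ceiling on the turnover time, the mean wait of a substrate before it becomes intermediate A. It is a loose reading, taken from differences of scattered points.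

I set this against one other time, the time in the vessel. Their ratio is the turnover count (the Damköhler number). A closed flask keeps e to the minus the count of its substrate; a steady tank lets out one over one plus the count.

| Set-up | Turnovers, lower estimate | Substrate left, upper estimate |
|---|---|---|
| Thursday's | 5.78 | 0.309 % |
| Wednesday's, last of the dose | 2.89 | 5.55 % |
| Friday's | 5.78 | 14.7 % |

So I expected Friday's to leave the most substrate of these, and I placed it below Wednesday's and Thursday's.

The forecast gave Saturday's > Thursday's > Wednesday's > Friday's, with 69 %, 46 %, 68 % and 61 % in the order Saturday's, Friday's, Thursday's, Wednesday's, and called Saturday's “nearly tied with Thursday”.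

The flask gave Thursday's > Saturday's > Wednesday's > Friday's: Thursday's 67.8 %, Saturday's 65.3 %, Wednesday's 60.7 %, Friday's 47.1 %.

    substrate → intermediate A (k = 0.0275 h⁻¹)
    partner + intermediate A → intermediate B (k = 0.0152 M⁻¹ h⁻¹)
    partner + intermediate B → target (k = 0.217 M⁻¹ h⁻¹)
    intermediate B → side product (k = 0.0624 h⁻¹)
    partner + protic impurity → quenched reagent (k = 0.286 M⁻¹ h⁻¹)

Saturday's tank, at [partner] 0.647 M, gave less target than Thursday's flask. Its 100 d on average against the ceiling of 1.73 d makes at least 57.8 turnovers, so I reckon at most 1.70 % of the substrate left, and Saturday's outlet held 1.49 %.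

The numbers in the tables are calculated on assumed constants.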